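The route rests on disconnecting the C4–C4a bond of the 2H-pyran ring B. Because C8 carries oxygen, C4a is the only free arene carbon ortho to O1, so a gold-activated terminal alkyne C3≡C4 attached to C2 can close only 6-endo onto C4a. One operation forms ring B and leaves the C2–O1 bond, and with it the (R)-configured quaternary C2, untouched. The precursor is an aryl tertiary-propargyl ether made by SNAr from a citramalate-derived alkynol. It carries bromine at the future C5, an allyl ether on the future C8 oxygen (removable without acid, which the target's tertiary allylic alcohol would not survive) and a TIPS-protected hydroxyethyl arm.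

Key step: step 8

Remark: 2H-chromenes can racemise at C2 by reversible electrocyclic ring opening, so every operation from step 8 onward is planned at or below room temperature and with exclusion of light.

Step 1
Reactants: 1 (R)-citramalic acid
Product: 2 [(4R)-2,2,4-trimethyl-5-oxo-1,3-dioxolan-4-yl]acetic acid
Conditions: 2,2-dimethoxypropane, TsOH·H2O (cat.), rt
Reagents that add atoms: 2,2-dimethoxypropane COC(C)(C)OC
Why: Acid-catalysed transketalisation ties the tertiary hydroxyl and the adjacent carboxyl into a five-membered 1,3-dioxolan-4-one, which differentiates the two carboxyl groups without touching the stereocentre.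

Step 2
Reactants: 2 [(4R)-2,2,4-trimethyl-5-oxo-1,3-dioxolan-4-yl]acetic acid
Product: 3 (5R)-5-(2-hydroxyethyl)-2,2,5-trimethyl-1,3-dioxolan-4-one
Conditions: BH3·SMe2, THF, 0 °C → rt; MeOH quench
Reagents that add atoms: none
Why: Chemoselective borane reduction of a free carboxylic acid beside the ester-like dioxolanone carbonyl should give the primary alcohol, and the non-acidic methanol quench is chosen to avoid translactonisation.

Step 3
Reactants: 3 (5R)-5-(2-hydroxyethyl)-2,2,5-trimethyl-1,3-dioxolan-4-one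
Product: 4 (5R)-2,2,5-trimethyl-5-{2-[(triisopropylsilyl)oxy]ethyl}-1,3-dioxolan-4-one
Conditions: TIPSCl, imidazole, DMF, rt
Reagents that add atoms: triisopropylsilyl chloride CC(C)[Si](Cl)(C(C)C)C(C)C
Why: Standard silylation of a primary alcohol, with the bulky TIPS group chosen because it should not migrate to the tertiary alkoxide of step 5 and its oxygen should not engage the activated alkyne in step 8.

Step 4
Reactants: 4 (5R)-2,2,5-trimethyl-5-{2-[(triisopropylsilyl)oxy]ethyl}-1,3-dioxolan-4-one
Product: 7 (3R)-3-methyl-5-[(triisopropylsilyl)oxy]pent-1-yn-3-ol, via dioxolan-4-ol hemiacetal 5 (not isolated), via α-hydroxy aldehyde 6 (not isolated)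
Conditions: i-Bu2AlH, CH2Cl2, −78 °C; then MeOH, K2CO3, dimethyl (1-diazo-2-oxopropyl)phosphonate, −78 °C → rt
Reagents that add atoms: dimethyl (1-diazo-2-oxopropyl)phosphonate CC(=O)C(=[N+]=[N-])P(=O)(OC)OC
Why: Partial hydride reduction of the dioxolanone stops at the cyclic hemiacetal, which in basic methanol opens with loss of acetone to the α-hydroxy aldehyde that undergoes Ohira–Bestmann (Seyferth–Gilbert) homologation in the same flask, the quaternary carbinol carbon having no α-hydrogen to epimerise.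

Step 5
Reactants: 7 (3R)-3-methyl-5-[(triisopropylsilyl)oxy]pent-1-yn-3-ol; 8 4-bromo-2-fluorobenzaldehyde
Product: 10 4-bromo-2-({(3R)-3-methyl-5-[(triisopropylsilyl)oxy]pent-1-yn-3-yl}oxy)benzaldehyde, via potassium alkoxide 9 (not isolated)
Conditions: KN(SiMe3)2 (0.98 equiv), THF, −40 °C; then 8, −40 °C → rt
Reagents that add atoms: none
Why: Nucleophilic aromatic substitution (SNAr) of the fluoride activated by the ortho formyl group forms the aryl–oxygen bond from the alkoxide side, so the carbinol C–O bond and the configuration are retained, and fluoride is displaced far faster than the para bromide.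

Step 6
Reactants: 10 4-bromo-2-({(3R)-3-methyl-5-[(triisopropylsilyl)oxy]pent-1-yn-3-yl}oxy)benzaldehyde
Product: 12 4-bromo-2-({(3R)-3-methyl-5-[(triisopropylsilyl)oxy]pent-1-yn-3-yl}oxy)phenol, via aryl formate 11 (not isolated)
Conditions: mCPBA, CH2Cl2, 0 °C → rt; aq. Na2S2O3/NaHCO3 wash; then K2CO3 (cat.), MeOH, 0 °C
Reagents that add atoms: 3-chloroperoxybenzoic acid OOC(=O)c1cccc(Cl)c1
Why: Dakin-type Baeyer–Villiger oxidation, in which the ortho-alkoxy aryl group migrates to give the aryl formate that mild methanolysis cleaves, while the alkyne, the silyl ether and the aryl bromide are inert to the peracid.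

Step 7
Reactants: 12 4-bromo-2-({(3R)-3-methyl-5-[(triisopropylsilyl)oxy]pent-1-yn-3-yl}oxy)phenol
Product: 13 1-(allyloxy)-4-bromo-2-({(3R)-3-methyl-5-[(triisopropylsilyl)oxy]pent-1-yn-3-yl}oxy)benzene
Conditions: allyl bromide, K2CO3, DMF, rt
Reagents that add atoms: allyl bromide C=CCBr
Why: Williamson etherification of the phenoxide installs an allyl ether, which tolerates organolithium, Grignard and hydroxide conditions and can be removed at the end under near-neutral palladium catalysis.

Step 8
Reactants: 13 1-(allyloxy)-4-bromo-2-({(3R)-3-methyl-5-[(triisopropylsilyl)oxy]pent-1-yn-3-yl}oxy)benzene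
Product: 14 (2R)-8-(allyloxy)-5-bromo-2-methyl-2-{2-[(triisopropylsilyl)oxy]ethyl}-2H-chromene
Conditions: Ph3PAuNTf2 (3 mol%), CH2Cl2, 0 °C → rt, dark
Reagents that add atoms: none
Why: The cationic gold centre π-activates the terminal alkyne C3≡C4, arene carbon C4a attacks C4 in a Friedel–Crafts manner, and rearomatisation followed by protodeauration at C3 releases the 2H-chromene. The closest known reaction type is the gold-catalysed intramolecular hydroarylation of aryl propargyl ethers, including 1,1-disubstituted ones, to 2H-chromenes. Ring B is closed in the 6-endo-dig mode. No stereocentre is created, and C2 keeps its citramalate-derived (R) configuration because no bond at C2, in particular C2–O1, is broken. Site selectivity is secured by the substitution pattern, C4a being the only free position ortho to O1 since C8 bears the allyloxy group, and chemoselectivity by the saturated TIPS-capped arm, which offers neither an enyne partner nor a free hydroxyl. The step also needs cyclisation to outrun ionisation of the tertiary propargylic C–O bond, which the non-acidic catalyst and low temperature should favour.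

Step 9
Reactants: 14 (2R)-8-(allyloxy)-5-bromo-2-methyl-2-{2-[(triisopropylsilyl)oxy]ethyl}-2H-chromene
Product: 15 2-[(2R)-8-(allyloxy)-5-bromo-2-methyl-2H-chromen-2-yl]ethanol
Conditions: Bu4NF, THF, 0 °C → rt
Reagents that add atoms: none
Why: Fluoride-mediated desilylation is orthogonal to the aryl allyl ether, the aryl bromide and the chromene.

Step 10
Reactants: 15 2-[(2R)-8-(allyloxy)-5-bromo-2-methyl-2H-chromen-2-yl]ethanol
Product: 17 (3E)-5-[(2R)-8-(allyloxy)-5-bromo-2-methyl-2H-chromen-2-yl]pent-3-en-2-one, via chromenylacetaldehyde 16 (not isolated)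
Conditions: Dess–Martin periodinane, Ph3P=CHC(O)CH3 (3 equiv), CH2Cl2, 0 °C → rt
Reagents that add atoms: 1-(triphenylphosphoranylidene)propan-2-one CC(=O)C=P(c1ccccc1)(c1ccccc1)c1ccccc1
Why: Running the Dess–Martin oxidation in the presence of the stabilised ylide (tandem oxidation–Wittig olefination) should intercept the β-aryloxy aldehyde as it forms, before it can eliminate the phenoxide, and the acyl-stabilised ylide gives the (E)-enone.

Step 11
Reactants: 17 (3E)-5-[(2R)-8-(allyloxy)-5-bromo-2-methyl-2H-chromen-2-yl]pent-3-en-2-one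
Product: 18 (3E)-5-[(2R)-8-(allyloxy)-5-bromo-2-methyl-2H-chromen-2-yl]-2-methylpent-3-en-2-ol
Conditions: MeMgBr, CeCl3, THF, −78 °C
Reagents that add atoms: methylmagnesium bromide C[Mg]Br
Why: The weakly basic organocerium reagent should add 1,2 to the enone without enolising its γ-position, giving the tertiary allylic alcohol and leaving the aryl bromide untouched.

Step 12
Reactants: 18 (3E)-5-[(2R)-8-(allyloxy)-5-bromo-2-methyl-2H-chromen-2-yl]-2-methylpent-3-en-2-ol
Product: 20 (2R)-8-(allyloxy)-2-[(2E)-4-hydroxy-4-methylpent-2-en-1-yl]-2-methyl-2H-chromene-5-carbaldehyde, via dilithio species 19 (not isolated)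
Conditions: n-BuLi (2.2 equiv), THF, −78 °C; then DMF, −78 °C → 0 °C
Reagents that add atoms: N,N-dimethylformamide CN(C)C=O
Why: After deprotonation of the hydroxyl, bromine–lithium exchange and trapping of the aryllithium with DMF (Bouveault-type formylation) installs the C5 aldehyde, the allyl ether and the chromene being inert at −78 °C.

Step 13
Reactants: 21 1-(2,4-dihydroxyphenyl)ethanone
Product: 22 1-[2,4-bis(allyloxy)phenyl]ethanone
Conditions: allyl bromide, K2CO3, DMF, 60 °C
Reagents that add atoms: allyl bromide C=CCBr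
Why: Double Williamson etherification, with mild heating to alkylate the hydrogen-bonded 2-hydroxyl as well.

Step 14
Reactants: 20 (2R)-8-(allyloxy)-2-[(2E)-4-hydroxy-4-methylpent-2-en-1-yl]-2-methyl-2H-chromene-5-carbaldehyde; 22 1-[2,4-bis(allyloxy)phenyl]ethanone
Product: 23 (2E)-1-[2,4-bis(allyloxy)phenyl]-3-{(2R)-8-(allyloxy)-2-[(2E)-4-hydroxy-4-methylpent-2-en-1-yl]-2-methyl-2H-chromen-5-yl}prop-2-en-1-one
Conditions: KOH, EtOH, rt
Reagents that add atoms: none
Why: Claisen–Schmidt (crossed aldol) condensation of the non-enolisable aryl aldehyde with the methyl ketone should give the (E)-chalcone, the allyl ethers and the tertiary alcohol being stable to ethanolic hydroxide.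

Step 15
Reactants: 23 (2E)-1-[2,4-bis(allyloxy)phenyl]-3-{(2R)-8-(allyloxy)-2-[(2E)-4-hydroxy-4-methylpent-2-en-1-yl]-2-methyl-2H-chromen-5-yl}prop-2-en-1-one
Product: 24 1-[2,4-bis(allyloxy)phenyl]-3-{(2R)-8-(allyloxy)-2-[(2E)-4-hydroxy-4-methylpent-2-en-1-yl]-2-methyl-2H-chromen-5-yl}propan-1-one
Conditions: [(Ph3P)CuH]6, toluene, H2O (2 equiv), rt
Reagents that add atoms: none
Why: The phosphine copper hydride effects conjugate (1,4) reduction of the enone only, leaving the chromene C3=C4 bond, the side-chain alkene, the allyl ethers and the ketone intact.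

Step 16
Reactants: 24 1-[2,4-bis(allyloxy)phenyl]-3-{(2R)-8-(allyloxy)-2-[(2E)-4-hydroxy-4-methylpent-2-en-1-yl]-2-methyl-2H-chromen-5-yl}propan-1-one
Product: 25 1-(2,4-dihydroxyphenyl)-3-{(2R)-8-hydroxy-2-[(2E)-4-hydroxy-4-methylpent-2-en-1-yl]-2-methyl-2H-chromen-5-yl}propan-1-one
Conditions: Pd(PPh3)4 (5 mol%), morpholine, THF, rt
Reagents that add atoms: none
Why: Palladium-catalysed allyl transfer to morpholine (Tsuji–Trost-type deallylation) should free the three phenols at room temperature without acid, so the tertiary allylic alcohol and the C2 stereocentre are not endangered.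

Compound list
1 | (R)-citramalic acid, (2R)-2-hydroxy-2-methylbutanedioic acid | OC(=O)C[C@](O)(C)C(=O)O | starting material
2 | [(4R)-2,2,4-trimethyl-5-oxo-1,3-dioxolan-4-yl]acetic acid | OC(=O)C[C@@]1(C)OC(C)(C)OC1=O | intermediate
3 | (5R)-5-(2-hydroxyethyl)-2,2,5-trimethyl-1,3-dioxolan-4-one | OCC[C@@]1(C)OC(C)(C)OC1=O | intermediate
4 | (5R)-2,2,5-trimethyl-5-{2-[(triisopropylsilyl)oxy]ethyl}-1,3-dioxolan-4-one | CC(C)[Si](C(C)C)(C(C)C)OCC[C@@]1(C)OC(C)(C)OC1=O | intermediate
5 | (5R)-2,2,5-trimethyl-5-{2-[(triisopropylsilyl)oxy]ethyl}-1,3-dioxolan-4-ol (both C4 epimers) | CC(C)[Si](C(C)C)(C(C)C)OCC[C@@]1(C)OC(C)(C)OC1O | intermediate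
6 | (2R)-2-hydroxy-2-methyl-4-[(triisopropylsilyl)oxy]butanal | CC(C)[Si](C(C)C)(C(C)C)OCC[C@](O)(C)C=O | intermediate
7 | (3R)-3-methyl-5-[(triisopropylsilyl)oxy]pent-1-yn-3-ol | CC(C)[Si](C(C)C)(C(C)C)OCC[C@](O)(C)C#C | intermediate
8 | 4-bromo-2-fluorobenzaldehyde | O=Cc1ccc(Br)cc1F | starting material
9 | potassium (3R)-3-methyl-5-[(triisopropylsilyl)oxy]pent-1-yn-3-olate | CC(C)[Si](C(C)C)(C(C)C)OCC[C@]([O-])(C)C#C.[K+] | intermediate
10 | 4-bromo-2-({(3R)-3-methyl-5-[(triisopropylsilyl)oxy]pent-1-yn-3-yl}oxy)benzaldehyde | CC(C)[Si](C(C)C)(C(C)C)OCC[C@](Oc1cc(Br)ccc1C=O)(C)C#C | intermediate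
11 | 4-bromo-2-({(3R)-3-methyl-5-[(triisopropylsilyl)oxy]pent-1-yn-3-yl}oxy)phenyl formate | CC(C)[Si](C(C)C)(C(C)C)OCC[C@](Oc1cc(Br)ccc1OC=O)(C)C#C | intermediate
12 | 4-bromo-2-({(3R)-3-methyl-5-[(triisopropylsilyl)oxy]pent-1-yn-3-yl}oxy)phenol | CC(C)[Si](C(C)C)(C(C)C)OCC[C@](Oc1cc(Br)ccc1O)(C)C#C | intermediate
13 | 1-(allyloxy)-4-bromo-2-({(3R)-3-methyl-5-[(triisopropylsilyl)oxy]pent-1-yn-3-yl}oxy)benzene (key-step precursor) | CC(C)[Si](C(C)C)(C(C)C)OCC[C@](Oc1cc(Br)ccc1OCC=C)(C)C#C | intermediate
14 | (2R)-8-(allyloxy)-5-bromo-2-methyl-2-{2-[(triisopropylsilyl)oxy]ethyl}-2H-chromene (key-step product) | CC(C)[Si](C(C)C)(C(C)C)OCC[C@]1(C)C=Cc2c(Br)ccc(OCC=C)c2O1 | intermediate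
15 | 2-[(2R)-8-(allyloxy)-5-bromo-2-methyl-2H-chromen-2-yl]ethanol | OCC[C@]1(C)C=Cc2c(Br)ccc(OCC=C)c2O1 | intermediate
16 | [(2R)-8-(allyloxy)-5-bromo-2-methyl-2H-chromen-2-yl]acetaldehyde | O=CC[C@]1(C)C=Cc2c(Br)ccc(OCC=C)c2O1 | intermediate
17 | (3E)-5-[(2R)-8-(allyloxy)-5-bromo-2-methyl-2H-chromen-2-yl]pent-3-en-2-one | CC(=O)/C=C/C[C@]1(C)C=Cc2c(Br)ccc(OCC=C)c2O1 | intermediate
18 | (3E)-5-[(2R)-8-(allyloxy)-5-bromo-2-methyl-2H-chromen-2-yl]-2-methylpent-3-en-2-ol | CC(C)(O)/C=C/C[C@]1(C)C=Cc2c(Br)ccc(OCC=C)c2O1 | intermediate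
19 | {(2R)-8-(allyloxy)-2-[(2E)-4-(lithiooxy)-4-methylpent-2-en-1-yl]-2-methyl-2H-chromen-5-yl}lithium | [Li]OC(C)(C)/C=C/C[C@]1(C)C=Cc2c([Li])ccc(OCC=C)c2O1 | intermediate
20 | (2R)-8-(allyloxy)-2-[(2E)-4-hydroxy-4-methylpent-2-en-1-yl]-2-methyl-2H-chromene-5-carbaldehyde | CC(C)(O)/C=C/C[C@]1(C)C=Cc2c(C=O)ccc(OCC=C)c2O1 | intermediate
21 | 1-(2,4-dihydroxyphenyl)ethanone | CC(=O)c1ccc(O)cc1O | starting material
22 | 1-[2,4-bis(allyloxy)phenyl]ethanone | CC(=O)c1ccc(OCC=C)cc1OCC=C | intermediate
23 | (2E)-1-[2,4-bis(allyloxy)phenyl]-3-{(2R)-8-(allyloxy)-2-[(2E)-4-hydroxy-4-methylpent-2-en-1-yl]-2-methyl-2H-chromen-5-yl}prop-2-en-1-one | CC(C)(O)/C=C/C[C@]1(C)C=Cc2c(/C=C/C(=O)c3ccc(OCC=C)cc3OCC=C)ccc(OCC=C)c2O1 | intermediate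
24 | 1-[2,4-bis(allyloxy)phenyl]-3-{(2R)-8-(allyloxy)-2-[(2E)-4-hydroxy-4-methylpent-2-en-1-yl]-2-methyl-2H-chromen-5-yl}propan-1-one | CC(C)(O)/C=C/C[C@]1(C)C=Cc2c(CCC(=O)c3ccc(OCC=C)cc3OCC=C)ccc(OCC=C)c2O1 | intermediate
25 | 1-(2,4-dihydroxyphenyl)-3-{(2R)-8-hydroxy-2-[(2E)-4-hydroxy-4-methylpent-2-en-1-yl]-2-methyl-2H-chromen-5-yl}propan-1-one | CC(C)(O)/C=C/C[C@]1(C)C=Cc2c(CCC(=O)c3ccc(O)cc3O)ccc(O)c2O1 | target

Total step count: 16. Longest linear sequence: 15 steps (steps 1–12 and 14–16, from (R)-citramalic acid); step 13 is a one-step side branch.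

Steps most likely to fail

Step 8. The gold centre may ionise the tertiary propargylic C2–O1 bond instead of promoting ring closure, which would erode the configuration or cleave the ether; attack at C4a, which is flanked by bromine, may also be slow. The fallback sets out from 13 and replaces metal π-activation by a metal-free electrophilic cyclisation. Iodonium-induced 6-endo iodoarylation (I2, NaHCO3, CH3NO2, rt) should give (2R)-8-(allyloxy)-5-bromo-3-iodo-2-methyl-2-{2-[(triisopropylsilyl)oxy]ethyl}-2H-chromene F1. Selective iodine–magnesium exchange of the alkenyl iodide with i-PrMgCl·LiCl (THF, −40 °C), which should leave the electron-rich aryl bromide alone, followed by protonation with MeOH at that temperature, comes back to the route at 14.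

Step 5. The hindered tertiary alkoxide (or a trace of acetylide) may add to the formyl group instead of substituting at the fluorinated carbon, and hydride-transfer side reactions of the aldehyde may follow. The fallback sets out from 7 and uses a nitrile as the activating group. SNAr of alkoxide 9 on 4-bromo-2-fluorobenzonitrile (THF, 0 °C → rt) should give 4-bromo-2-({(3R)-3-methyl-5-[(triisopropylsilyl)oxy]pent-1-yn-3-yl}oxy)benzonitrile F2. Reduction with i-Bu2AlH (toluene, −78 °C) and mild aqueous hydrolysis of the aldimine comes back to the route at 10.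

Step 4. The dioxolanone may be over-reduced, or the cyclic hemiacetal may release the aldehyde too slowly for the one-pot homologation. The fallback sets out from 4 and separates the operations. Exhaustive reduction with LiAlH4 (THF, 0 °C) should give (2R)-2-methyl-4-[(triisopropylsilyl)oxy]butane-1,2-diol F3. Chemoselective oxidation of its primary hydroxyl (TEMPO cat., PhI(OAc)2, CH2Cl2, rt) gives the hydroxy aldehyde 6 as an isolated compound, and Ohira–Bestmann homologation (K2CO3, MeOH, 0 °C → rt) comes back to the route at 7.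

Further compounds
F1 | step 8 | (2R)-8-(allyloxy)-5-bromo-3-iodo-2-methyl-2-{2-[(triisopropylsilyl)oxy]ethyl}-2H-chromene | CC(C)[Si](C(C)C)(C(C)C)OCC[C@]1(C)C(I)=Cc2c(Br)ccc(OCC=C)c2O1
F2 | step 5 | 4-bromo-2-({(3R)-3-methyl-5-[(triisopropylsilyl)oxy]pent-1-yn-3-yl}oxy)benzonitrile | CC(C)[Si](C(C)C)(C(C)C)OCC[C@](Oc1cc(Br)ccc1C#N)(C)C#C
F3 | step 4 | (2R)-2-methyl-4-[(triisopropylsilyl)oxy]butane-1,2-diol | CC(C)[Si](C(C)C)(C(C)C)OCC[C@](O)(C)CO
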